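Labels: C1 methyl-bearing fusion carbon, C2/C3 methylenes, C4 tertiary carbinol, C5 fusion methine, C6 acyloxy methine, C7 methylene, C8=C9 alkene, C10 ketone. The plan rests on cutting C1–C10. The oxygens on C6 and C10 stand 1,4 across the C5–C1 bond shared by the five- and seven-membered rings. C1 can therefore serve as β-carbon of a C6 enone and C10 as a nucleophilic acyl radical. One 7-endo closure then makes the cycloheptane, quaternary C1 and the C5 fusion centre. Its precursor is a 2-methylcyclopentenyl ketone, with C4 taken from (S)-terpinen-4-ol as a silyl ether, whose C7–C9 chain ends in a C10 phenyl selenoester.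

Key step: step 12

Remark 1: (S)-terpinen-4-ol is assumed to be bought or enriched in high enantiomeric purity; C4 is never a reaction centre, so this purity carries through.
Remark 2: C6 arrives with the terpinen-4-ol carbons, so the side chain needs only four backbone carbons (C7–C10, a 2-methylbutane-1,4-diyl unit). A chain cut from 3-methylpentane-1,5-diol would be one carbon too long, so 3-methylbut-3-en-1-ol is used instead.
Remark 3: The chain is racemic at C8, so compounds 12 to 25 are C8 epimer mixtures that merge when C8 becomes trigonal in step 18.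

Step 1
Reactants: 1 (S)-terpinen-4-ol
Product: 2 (S)-terpinen-4-ol triethylsilyl ether
Conditions: TESOTf, 2,6-lutidine, CH2Cl2, 0 °C to rt
Reagents that add atoms: triethylsilyl trifluoromethanesulfonate, CC[Si](CC)(CC)OS(=O)(=O)C(F)(F)F
Why: Silyl triflate silylation of a hindered tertiary alcohol is routine and leaves C4 untouched; it is done first so that in steps 2 and 3 the C4 oxygen can neither close a lactol onto the C1 ketone, start a retro-aldol cleavage, nor rival the C1 hydroxyl as the group lost on dehydration.

Step 2
Reactants: 2 (S)-terpinen-4-ol triethylsilyl ether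
Product: 4 (S)-3-isopropyl-6-oxo-3-(triethylsilyloxy)heptanal, via secondary ozonide 3 (not isolated)
Conditions: O3, CH2Cl2, −78 °C; then Me2S, −78 °C to rt
Reagents that add atoms: ozone, [O-][O+]=O
Why: Ozonolysis with reductive work-up cleaves the only alkene, turning the methyl-bearing carbon into the C1 methyl ketone and the alkene CH into the C6 aldehyde, while the silyl ether and C4 are inert.

Step 3
Reactants: 4 (S)-3-isopropyl-6-oxo-3-(triethylsilyloxy)heptanal
Product: 5 (R)-5-isopropyl-2-methyl-5-(triethylsilyloxy)cyclopent-1-ene-1-carbaldehyde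
Conditions: piperidine (0.2 equiv), AcOH (0.2 equiv), 4 Å MS, PhMe, 60 °C
Reagents that add atoms: none
Why: Amine-catalysed intramolecular aldol condensation (enamine of the more reactive aldehyde, 5-enolexo attack of C5 on the C1 ketone, helped by quaternary C4 in the tether) and loss of the free C1 hydroxyl give the tetrasubstituted enal; C4 keeps its geometry and becomes R only through a change of CIP ranking.

Step 4
Reactants: 6 3-methylbut-3-en-1-ol
Product: 7 1-methoxy-4-[(3-methylbut-3-enyloxy)methyl]benzene (PMB ether of 6)
Conditions: NaH, PMBCl, Bu4NI (cat.), THF/DMF, 0 °C to rt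
Reagents that add atoms: 4-methoxybenzyl chloride, COc1ccc(CCl)cc1
Why: Williamson ether synthesis on a primary alkoxide; the PMB ether survives organomagnesium and periodinane chemistry and is later removed oxidatively without harm to the C4 silyl ether.

Step 5
Reactants: 7 PMB ether of 3-methylbut-3-en-1-ol
Product: 9 4-(4-methoxybenzyloxy)-2-methylbutan-1-ol (racemic), via B-alkyl-9-BBN adduct 8 (not isolated)
Conditions: 9-BBN, THF, 0 °C to rt; then NaOH, H2O2, 0 °C
Reagents that add atoms: hydrogen peroxide, OO; 9-borabicyclo[3.3.1]nonane, B1C2CCCC1CCC2 (boron and its ring held only in 8)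
Why: Hydroboration–oxidation of a 1,1-disubstituted alkene is anti-Markovnikov, so the hydroxyl lands on the terminal carbon (future C7) and the two chain ends are told apart without a selectivity problem; C8 forms racemic, which is harmless because it becomes trigonal in step 18.

Step 6
Reactants: 9 4-(4-methoxybenzyloxy)-2-methylbutan-1-ol
Product: 10 1-[(4-bromo-3-methylbutoxy)methyl]-4-methoxybenzene
Conditions: CBr4, PPh3, CH2Cl2, 0 °C
Reagents that add atoms: carbon tetrabromide, BrC(Br)(Br)Br
Why: Appel reaction, an SN2 displacement of the oxyphosphonium ion by bromide under neutral conditions that a PMB ether tolerates.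

Step 7
Reactants: 10 1-[(4-bromo-3-methylbutoxy)methyl]-4-methoxybenzene; 5 (R)-5-isopropyl-2-methyl-5-(triethylsilyloxy)cyclopent-1-ene-1-carbaldehyde
Product: 12 1-[(R)-5-isopropyl-2-methyl-5-(triethylsilyloxy)cyclopent-1-en-1-yl]-5-(4-methoxybenzyloxy)-3-methylpentan-1-ol (C6 and C8 epimers), via Grignard reagent 11 (not isolated)
Conditions: Mg (I2-activated), THF, rt to 40 °C; then 5, THF, −78 to 0 °C
Reagents that add atoms: magnesium, [Mg] (held only in 11, lost on work-up)
Why: 1,2-Addition of a primary Grignard reagent to an enal whose β-carbon is fully substituted, so conjugate addition is blocked; the C6 carbinol centre forms unselectively and is erased in step 8.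

Step 8
Reactants: 12 allylic alcohol
Product: 13 1-[(R)-5-isopropyl-2-methyl-5-(triethylsilyloxy)cyclopent-1-en-1-yl]-5-(4-methoxybenzyloxy)-3-methylpentan-1-one
Conditions: DMP, CH2Cl2, 0 °C to rt
Reagents that add atoms: none
Why: Dess–Martin oxidation of a secondary allylic alcohol under near-neutral conditions gives the tetrasubstituted enone without touching the PMB or silyl ether.

Step 9
Reactants: 13 PMB-protected enone
Product: 14 5-hydroxy-1-[(R)-5-isopropyl-2-methyl-5-(triethylsilyloxy)cyclopent-1-en-1-yl]-3-methylpentan-1-one
Conditions: DDQ, CH2Cl2/H2O (pH 7), 0 °C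
Reagents that add atoms: none
Why: Oxidative PMB cleavage (hydride abstraction from the electron-rich benzylic position, then hydrolysis of the oxocarbenium ion) is orthogonal to the silyl ether and to the electron-poor enone.

Step 10
Reactants: 14 primary alcohol
Product: 15 5-[(R)-5-isopropyl-2-methyl-5-(triethylsilyloxy)cyclopent-1-en-1-yl]-3-methyl-5-oxopentanoic acid
Conditions: TEMPO (cat.), NaOCl (cat.), NaClO2, MeCN/NaH2PO4–Na2HPO4 buffer (pH 6.7), 35 °C
Reagents that add atoms: sodium chlorite, [Na+].[O-]Cl=O
Why: TEMPO-catalysed oxidation with NaClO2 as terminal oxidant takes a primary alcohol through the aldehyde to the acid at near-neutral pH, where the tertiary silyl ether and the electron-poor alkene are safe.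

Step 11
Reactants: 15 keto acid
Product: 16 Se-phenyl 5-[(R)-5-isopropyl-2-methyl-5-(triethylsilyloxy)cyclopent-1-en-1-yl]-3-methyl-5-oxopentaneselenoate
Conditions: (PhSe)2, Bu3P, CH2Cl2, rt
Reagents that add atoms: diphenyl diselenide, c1ccc(cc1)[Se][Se]c1ccccc1
Why: Phosphine–diselenide activation (acyloxyphosphonium ion captured by phenylselenolate) turns acids into Se-phenyl selenoesters under neutral conditions, and the hindered tetrasubstituted enone should take up neither selenol nor phosphine.

Step 12
Reactants: 16 Se-phenyl selenoester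
Product: 18 (1S,4R,5R)-4-(triethylsilyloxy)daucane-6,10-dione (trans-fused hydroazulenedione: C1 methyl and C4 silyloxy on one face; H5, C10 and isopropyl on the other; C8 epimers), via cis-fused C5 epimer 17 (not isolated)
Conditions: (Me3Si)3SiH (slow addition), Et3B, air, PhMe (0.005 M), rt; then DBU, rt
Reagents that add atoms: none
Why: Ethyl radicals from Et3B/air start a chain in which (Me3Si)3Si• takes the PhSe group from 16, the nucleophilic C10 acyl radical adds to C1, the electron-poor β-carbon of the C6 enone, and the resulting C5 α-keto radical abstracts hydrogen from the silane. The closest known reaction type is the reductive cyclisation of acyl selenides onto enones and acrylates (intramolecular Giese addition), including endo closures to cycloheptanones and closures onto methyl-bearing alkene carbons. The single new ring, cycloheptane C1–C5–C6–C7–C8–C9–C10, closes 7-endo-trig with C6=O inside it, because 6-exo attack at C5 is polarity-mismatched and would place a quaternary carbon next to fully substituted C4. C1 is controlled by C4: the acyl group on C5 must twist out of the crowded enone plane, its small carbonyl oxygen should lean towards the C4 oxygen rather than the isopropyl group, the silyl group covers that same face, and so C7–C10 should hang on and attack from the face anti to OSiEt3, leaving the C1 methyl syn to it. C5 is set under thermodynamic control: hydrogen transfer may give cis-fused 17, and DBU should equilibrate it through the C6 enolate to trans-fused 18, in which C6 avoids the isopropyl group. The step needs ring closure to outrun hydrogen transfer to, and CO loss from, the acyl radical, which the slow donor (Me3Si)3SiH, high dilution, room temperature and the primary nature of the acyl radical secure, and both C8 epimers serve.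

Step 13
Reactants: 18 trans-fused dione silyl ether
Product: 19 (1S,4R,5R)-4-hydroxydaucane-6,10-dione
Conditions: HF·pyridine, pyridine, THF, 0 °C to rt
Reagents that add atoms: none
Why: Fluoride-driven silyl ether cleavage in a buffered, weakly acidic medium frees the C4 hydroxyl without forming the alkoxide that could open the β-hydroxy ketone by retro-aldol reaction.

Step 14
Reactants: 19 β-hydroxy dione
Product: 20 (1S,4R,5S,6S)-4,6-dihydroxydaucan-10-one
Conditions: Me4NBH(OAc)3, MeCN/AcOH (1:1), −20 to 0 °C
Reagents that add atoms: none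
Why: Evans–Saksena reduction: the C4 hydroxyl replaces an acetate on boron and hydride travels through a six-membered transition state to the C6 face syn to that hydroxyl, giving the 4,6-anti diol (6S), while C10, which sits on the opposite face of the cyclopentane and has no hydroxyl within reach, is not reduced by this mild reagent.

Step 15
Reactants: 21 4-hydroxybenzoic acid
Product: 23 4-(tert-butyldimethylsilyloxy)benzoic acid, via bis-silylated benzoate 22 (not isolated)
Conditions: TBSCl (2.2 equiv), imidazole, DMF, rt; then AcOH/THF/H2O, rt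
Reagents that add atoms: tert-butyldimethylsilyl chloride, CC(C)(C)[Si](C)(C)Cl
Why: Exhaustive silylation followed by selective hydrolysis of the far more labile silyl ester leaves the phenol TBS ether, chosen because buffered fluoride removes it at the end.

Step 16
Reactants: 20 (1S,4R,5S,6S)-4,6-dihydroxydaucan-10-one; 23 4-(tert-butyldimethylsilyloxy)benzoic acid
Product: 24 (1S,4R,5S,6S)-4-hydroxy-10-oxodaucan-6-yl 4-(tert-butyldimethylsilyloxy)benzoate
Conditions: DCC, DMAP (cat.), CH2Cl2, rt
Reagents that add atoms: none
Why: Steglich esterification acylates only the secondary C6 hydroxyl, because the tertiary C4 hydroxyl next to the isopropyl group is too hindered, and the C6–O bond is not broken, so the configuration is kept.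

Step 17
Reactants: 24 keto ester
Product: 25 (1S,4R,5S,6S)-4,10-bis(trimethylsilyloxy)dauc-9-en-6-yl 4-(tert-butyldimethylsilyloxy)benzoate
Conditions: TMSOTf, Et3N, CH2Cl2, 0 °C
Reagents that add atoms: trimethylsilyl trifluoromethanesulfonate, C[Si](C)(C)OS(=O)(=O)C(F)(F)F
Why: Soft enolisation with silyl triflate and amine: C10 can enolise only towards C9 because C1 is quaternary, so a single silyl enol ether forms, the C4 hydroxyl is capped at the same time, and no strong base is present that could cause acyl migration.

Step 18
Reactants: 25 silyl enol ether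
Product: 26 (1S,4R,5S,6S)-10-oxo-4-(trimethylsilyloxy)dauc-8-en-6-yl 4-(tert-butyldimethylsilyloxy)benzoate
Conditions: Pd(OAc)2 (1.1 equiv), MeCN, rt to 40 °C
Reagents that add atoms: none
Why: Saegusa–Ito oxidation: divalent palladium replaces silicon to give the C9-bound palladium enolate, and β-hydride elimination of the only available hydrogen, C8–H, gives the C8=C9 enone and merges both C8 epimers into one compound.

Step 19
Reactants: 26 protected enone
Product: 27 (1S,4R,5S,6S)-4-hydroxy-10-oxodauc-8-en-6-yl 4-hydroxybenzoate, i.e. (3R,3aS,4S,8aS)-3-hydroxy-3-isopropyl-6,8a-dimethyl-8-oxo-1,2,3,3a,4,5,8,8a-octahydroazulen-4-yl 4-hydroxybenzoate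
Conditions: TBAF, AcOH (1:1), THF, 0 °C
Reagents that add atoms: none
Why: Buffered fluoride cleaves the aryl TBS and the tertiary TMS ether, and the acetic acid keeps the medium from turning basic, which protects the product from vinylogous β-elimination of the C6 benzoate through C7 deprotonation.

Compound list
1 | (S)-terpinen-4-ol | CC1=CC[C@](O)(C(C)C)CC1 | starting material
2 | (S)-terpinen-4-ol triethylsilyl ether | CC1=CC[C@](O[Si](CC)(CC)CC)(C(C)C)CC1 | intermediate
3 | secondary ozonide of 2 (6,7,8-trioxabicyclo[3.2.1]octane) | CC12CC[C@@](O[Si](CC)(CC)CC)(C(C)C)CC(OO1)O2 | intermediate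
4 | (S)-3-isopropyl-6-oxo-3-(triethylsilyloxy)heptanal | O=CC[C@](O[Si](CC)(CC)CC)(C(C)C)CCC(C)=O | intermediate
5 | (R)-5-isopropyl-2-methyl-5-(triethylsilyloxy)cyclopent-1-ene-1-carbaldehyde | O=CC1=C(C)CC[C@@]1(O[Si](CC)(CC)CC)C(C)C | intermediate
6 | 3-methylbut-3-en-1-ol | CC(=C)CCO | starting material
7 | PMB ether of 3-methylbut-3-en-1-ol | CC(=C)CCOCc1ccc(OC)cc1 | intermediate
8 | 9-[4-(4-methoxybenzyloxy)-2-methylbutyl]-9-borabicyclo[3.3.1]nonane | COc1ccc(COCCC(C)CB2C3CCCC2CCC3)cc1 | intermediate
9 | 4-(4-methoxybenzyloxy)-2-methylbutan-1-ol | OCC(C)CCOCc1ccc(OC)cc1 | intermediate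
10 | 1-[(4-bromo-3-methylbutoxy)methyl]-4-methoxybenzene | BrCC(C)CCOCc1ccc(OC)cc1 | intermediate
11 | [4-(4-methoxybenzyloxy)-2-methylbutyl]magnesium bromide | Br[Mg]CC(C)CCOCc1ccc(OC)cc1 | intermediate
12 | C6 allylic alcohol (C10 PMB ether, C4 TES ether) | CC(CCOCc1ccc(OC)cc1)CC(O)C1=C(C)CC[C@@]1(O[Si](CC)(CC)CC)C(C)C | intermediate
13 | C6 enone (C10 PMB ether, C4 TES ether) | CC(CCOCc1ccc(OC)cc1)CC(=O)C1=C(C)CC[C@@]1(O[Si](CC)(CC)CC)C(C)C | intermediate
14 | C6 enone, C10 primary alcohol | CC(CCO)CC(=O)C1=C(C)CC[C@@]1(O[Si](CC)(CC)CC)C(C)C | intermediate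
15 | C6 enone, C10 carboxylic acid | CC(CC(=O)O)CC(=O)C1=C(C)CC[C@@]1(O[Si](CC)(CC)CC)C(C)C | intermediate
16 | C6 enone, C10 Se-phenyl selenoester | CC(CC(=O)[Se]c1ccccc1)CC(=O)C1=C(C)CC[C@@]1(O[Si](CC)(CC)CC)C(C)C | intermediate
17 | (1S,4R,5S)-4-(triethylsilyloxy)daucane-6,10-dione (cis-fused) | CC1CC(=O)[C@@]2(C)CC[C@@](O[Si](CC)(CC)CC)(C(C)C)[C@H]2C(=O)C1 | intermediate
18 | (1S,4R,5R)-4-(triethylsilyloxy)daucane-6,10-dione (trans-fused) | CC1CC(=O)[C@@]2(C)CC[C@@](O[Si](CC)(CC)CC)(C(C)C)[C@@H]2C(=O)C1 | intermediate
19 | (1S,4R,5R)-4-hydroxydaucane-6,10-dione | CC1CC(=O)[C@@]2(C)CC[C@@](O)(C(C)C)[C@@H]2C(=O)C1 | intermediate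
20 | (1S,4R,5S,6S)-4,6-dihydroxydaucan-10-one | CC1CC(=O)[C@@]2(C)CC[C@@](O)(C(C)C)[C@@H]2[C@@H](O)C1 | intermediate
21 | 4-hydroxybenzoic acid | OC(=O)c1ccc(O)cc1 | starting material
22 | tert-butyldimethylsilyl 4-(tert-butyldimethylsilyloxy)benzoate | CC(C)(C)[Si](C)(C)OC(=O)c1ccc(O[Si](C)(C)C(C)(C)C)cc1 | intermediate
23 | 4-(tert-butyldimethylsilyloxy)benzoic acid | OC(=O)c1ccc(O[Si](C)(C)C(C)(C)C)cc1 | intermediate
24 | (1S,4R,5S,6S)-4-hydroxy-10-oxodaucan-6-yl 4-(tert-butyldimethylsilyloxy)benzoate | CC1CC(=O)[C@@]2(C)CC[C@@](O)(C(C)C)[C@@H]2[C@@H](OC(=O)c2ccc(O[Si](C)(C)C(C)(C)C)cc2)C1 | intermediate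
25 | (1S,4R,5S,6S)-4,10-bis(trimethylsilyloxy)dauc-9-en-6-yl 4-(tert-butyldimethylsilyloxy)benzoate | CC1C=C(O[Si](C)(C)C)[C@@]2(C)CC[C@@](O[Si](C)(C)C)(C(C)C)[C@@H]2[C@@H](OC(=O)c2ccc(O[Si](C)(C)C(C)(C)C)cc2)C1 | intermediate
26 | (1S,4R,5S,6S)-10-oxo-4-(trimethylsilyloxy)dauc-8-en-6-yl 4-(tert-butyldimethylsilyloxy)benzoate | CC1=CC(=O)[C@@]2(C)CC[C@@](O[Si](C)(C)C)(C(C)C)[C@@H]2[C@@H](OC(=O)c2ccc(O[Si](C)(C)C(C)(C)C)cc2)C1 | intermediate
27 | (1S,4R,5S,6S)-4-hydroxy-10-oxodauc-8-en-6-yl 4-hydroxybenzoate | CC1=CC(=O)[C@@]2(C)CC[C@@](O)(C(C)C)[C@@H]2[C@@H](OC(=O)c2ccc(O)cc2)C1 | target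

Total step count: 19. Longest linear sequence: 15 (steps 1–3, 7–14, 16–19).

Steps most likely to fail

Step 12. Attack on the fully substituted, twisted C1 may be slow enough for hydrogen transfer to the acyl radical or CO loss to win. The tether may also reach the wrong face of C1.
The fallback forms the same C1–C10 bond by a stoichiometric single-electron reduction. That process has no hydrogen-donor chain and no acyl radical that can lose CO.
- It sets out from 14, which DMP oxidises to the C10 aldehyde F1.
- SmI2 with t-BuOH in THF at 0 °C should then bring about a ketyl–olefin reductive cyclisation onto the enone β-carbon. Trivalent samarium bridges the two oxygens, and the product is the 10-hydroxy-6-ketone F2.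
- DMP oxidation of the C10 carbinol, followed by the same DBU treatment, comes back to the route at 18.

Step 3. The enamine may expel the C4 silyloxy group by β-elimination, or the aldol may run in the wrong sense (methyl ketone enolate onto the aldehyde).
The fallback separates addition from dehydration, so that the reagent chooses the leaving group.
- It sets out from 4, which proline catalysis in DMSO at rt should take only as far as the β-hydroxy aldehyde F3.
- MsCl/Et3N (sulfene pathway) can derivatise only the free tertiary C1 hydroxyl, giving the C1 mesylate F4.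
- F4 loses methanesulfonate by E1cB elimination in the same medium, and the fallback comes back to the route at 5.

Step 14. Ligand exchange at the crowded tertiary hydroxyl may be sluggish, leading to no reaction or to undirected hydride attack with poor facial selectivity.
The fallback accepts attack from the open face and corrects C6 during ester formation.
- It sets out from 19, which Narasaka–Prasad reduction (Et2BOMe, NaBH4, THF/MeOH, −78 °C) should convert chemoselectively, through the boron chelate, into the 4,6-syn diol F5.
- Mitsunobu esterification of F5 with acid 23 (PPh3, DIAD, PhMe) inverts C6.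
- The fallback comes back to the route at 24, bypassing step 16.

Further compounds
F1 | step 12 | 5-[(R)-5-isopropyl-2-methyl-5-(triethylsilyloxy)cyclopent-1-en-1-yl]-3-methyl-5-oxopentanal | CC(CC=O)CC(=O)C1=C(C)CC[C@@]1(O[Si](CC)(CC)CC)C(C)C
F2 | step 12 | (1S,4R,5R)-10-hydroxy-4-(triethylsilyloxy)daucan-6-one (C8 and C10 epimers) | CC1CC(O)[C@@]2(C)CC[C@@](O[Si](CC)(CC)CC)(C(C)C)[C@@H]2C(=O)C1
F3 | step 3 | (5R)-2-hydroxy-5-isopropyl-2-methyl-5-(triethylsilyloxy)cyclopentane-1-carbaldehyde | O=CC1C(C)(O)CC[C@@]1(O[Si](CC)(CC)CC)C(C)C
F4 | step 3 | (3R)-2-formyl-3-isopropyl-1-methyl-3-(triethylsilyloxy)cyclopentyl methanesulfonate | O=CC1C(C)(OS(C)(=O)=O)CC[C@@]1(O[Si](CC)(CC)CC)C(C)C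
F5 | step 14 | (1S,4R,5S,6R)-4,6-dihydroxydaucan-10-one | CC1CC(=O)[C@@]2(C)CC[C@@](O)(C(C)C)[C@@H]2[C@H](O)C1
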